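The numbers in the tables stem from a simulated flask for an exercise; scatter was added.

A small charge of second nucleophile, 0.25 equiv in the ash run, already holds the target near 55.1%, and the dispute is what 0.500 equiv does once one partner is fed over 50 s.

| flask | substrate | first nucleophile | second nucleophile | remark | time |
|---|---|---|---|---|---|
| birch | 17 mM | 1 equiv | 0.50 equiv | run made earlier |  |
| ash | 17 mM | 1 equiv | 0.25 equiv | run made earlier |  |
| alder | 17 mM | 1 equiv | 1 equiv | run made earlier |  |
| Tuesday's | 17 mM | 1.00 equiv | 0.500 equiv | everything together at the start | 2.0 min |
| Wednesday's | 17 mM | 1.00 equiv (fed, over 50 s) | 0.500 equiv | all else is in the flask from the start; the feed brings no volume worth counting | 2.0 min |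
| Sunday's | 17 mM (fed, over 50 s) | 1.00 equiv | 0.500 equiv | all else is in the flask from the start; the feed brings no volume worth counting | 2.0 min |

| birch: time / s | birch: target / % | ash: time / s | ash: target / % | alder: time / s | alder: target / % |
|---|---|---|---|---|---|
| 10.0 | 39.6 | 12.0 | 54.3 | 10.0 | 19.3 |
| 20.0 | 43.1 | 30.0 | 55.1 | 20.0 | 20.2 |
| 50.0 | 45.7 | 60.0 | 53.1 | 40.0 | 23.8 |
| 120 | 45.7 | 90.0 | 53.0 | 90.0 | 19.3 |

(scatter of a reading: 1 percentage point)

- the flask that comes out highest in amount of target, in percent of the substrate charged, or "all alike" when all lie within 1.5 percentage points (Tuesday's / Wednesday's / Sunday's / all alike)
- target at the end, in percent of the substrate charged, Tuesday's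
- target at the end, in percent of the substrate charged, Wednesday's
- target at the end, in percent of the substrate charged, Sunday's

- a reading or a percentage of target counts all its forms, free or not

My colleague reads the runs as a contest of rates, in which the second nucleophile destroys the first about 7 times faster than substrate captures it and the first nucleophile then over-attacks the target, so that in Wednesday's flask, with every step first order in the fed first nucleophile, the outcome stays as in birch, while in Sunday's flask the quench finishes first and target meets excess nucleophile with substrate scarce, so that over-reaction grows.

I keep the count of a limiting reagent instead: target is the lower of two amounts, the substrate less the second nucleophile's charge, and the first nucleophile alive when substrate reaches it, which with the whole charge alive is 50.0%, the ledger. The birch rise reads as a substrate half-life of about 3.44 s, and the ash run, flat by 12.0 s, leaves 44.9% of its first nucleophile outside the target although its ledger stands at 75.0%, so I take the first nucleophile to halve by itself in about that same time, slowing as it thins. In Sunday's flask the feed runs far longer than that half-life, and at mid-feed 12.1% of the first nucleophile stands, which is my figure for Sunday's target. Tuesday's should repeat birch, and in Wednesday's flask the fed first nucleophile meets substrate already there, so I expect 50.0% less a little, the highest of the three.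

The forecast, on my colleague's side, says of Wednesday's flask “selectivity does not depend on the feed rate” and gives 45.5%, 45% and 32% for Tuesday's, Wednesday's and Sunday's, with Tuesday's highest.

The flasks give 44.4%, 48.6% and 10.4% in that order, so Wednesday's is highest, against my 50.0% and 12.1%, while my colleague's contest of rates keeps the alder run, where the ledger gives 0% and the reading stands near 20.2%.

    2 first nucleophile → homo dimer (k = 13.0 /M/s)
    substrate → intermediate (k = 0.250 /s)
    first nucleophile + intermediate → target (k = 2000 /M/s)
    crystals ⇌ target, rate k4*(cs4 - [target]) while solid is left; crystals form when [target] > cs4 (solubility = 0.560 mM, k = 7.50 /s)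
    target ⇌ isomer of the product (K = 0.430, k = 0.190 /s)
    second nucleophile + intermediate → other capture product (k = 4500 /M/s)

A neighbour of Wednesday's charged with 0.250 equiv of first nucleophile has a ledger of 25.0% and gives 23.6%. In Wednesday's flask substrate went to intermediate, that step half done by 2.78 s, while both nucleophiles took the intermediate, and at 0.833 min target stood at 48.6%, other capture product at 50.0%, and 20.9% of the first nucleophile's charge was still there. In Sunday's flask the first nucleophile stood at 0% of its charge by that same time, with homo dimer at 7.49 mM, and the intermediate formed from then on stayed, reaching 38.2% at 2.00 min.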